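**Plan**

1. Numbering follows 2H-chromene (O1, C2, C3, C4, C4a, C5–C8, C8a); ring A is the benzo ring and ring B the pyran ring. Retrosynthesis first removes the prenyl group from O7 and puts silyl groups on both phenol oxygens, then takes ring A back to its 6,8a-dihydro level.
2. The enabling feature: rings A and B are fused at C4a–C8a, and the other ring-B atoms O1–C2–C3–C4 link these two carbons by four atoms. That link can carry a C8a=C8–C7=C6 diene on O1 and a C4a≡C5 alkyne on C4, so C4a–C8a and C5–C6 are cut together in a retro-[4+2].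
3. The open-chain dienyne is then cut at the enol C–O bond (oxa-Michael addition to butynone), at C4–C4a (Sonogashira coupling) and at the alkyne terminus (aldehyde homologation).
4. Forward: three commercial pieces are joined into the chain (steps 1–8), rings A and B close together in step 9, ring A is aromatised in step 10, and the two phenol oxygens are handled in turn (steps 11–13).
5. Stereochemistry: the target is achiral. The Z C3=C4 alkene comes from syn diimide reduction of an iodoalkyne and is kept in the coupling, and the E enol ether comes from the oxa-Michael addition. The C8a centre of the cycloadduct is racemic and disappears on aromatisation.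

Key step: step 9

Remark: tris(2-biphenylyl) phosphite is taken as purchasable (otherwise it is made from 2-phenylphenol and PCl3 and is not counted as a step).

**Route**

Step 1
Reactants: 1 methyl 3-(4-hydroxyphenyl)propanoate
Product: 2 methyl 3-[4-(triisopropylsilyloxy)phenyl]propanoate
Conditions: i-Pr3SiCl, imidazole, DMF, rt
Reagents that add atoms: chlorotri(propan-2-yl)silane, CC(C)[Si](Cl)(C(C)C)C(C)C
Why: Silyl ether formation on the phenol with a hindered chlorosilane and imidazole gives an aryl silyl ether that should survive hydride, carbonate in methanol, amide base and the later selective removal of a triethylsilyl group.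

Step 2
Reactants: 2 methyl 3-[4-(triisopropylsilyloxy)phenyl]propanoate
Product: 3 3-[4-(triisopropylsilyloxy)phenyl]propanal
Conditions: i-Bu2AlH (1.05 equiv), CH2Cl2, −78 °C; MeOH, then aq. potassium sodium tartrate
Reagents that add atoms: none
Why: Partial reduction of a methyl ester with i-Bu2AlH at −78 °C should stop at the aldehyde because the aluminium hemiacetal persists until the quench.

Step 3
Reactants: 3 3-[4-(triisopropylsilyloxy)phenyl]propanal
Product: 4 [4-(but-3-yn-1-yl)phenoxy]tri(propan-2-yl)silane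
Conditions: dimethyl (1-diazo-2-oxopropyl)phosphonate, K2CO3, MeOH, 0 °C to rt
Reagents that add atoms: dimethyl (1-diazo-2-oxopropyl)phosphonate, COP(=O)(OC)C(=[N+]=[N-])C(C)=O
Why: The Ohira–Bestmann variant of the Seyferth–Gilbert homologation turns an enolisable aldehyde into the terminal alkyne under carbonate in methanol, which a hindered aryl silyl ether should tolerate.

Step 4
Reactants: 5 2-methylbut-3-yn-2-ol
Product: 6 4-iodo-2-methylbut-3-yn-2-ol
Conditions: NIS, AgNO3 (10 mol %), acetone, rt, dark
Reagents that add atoms: N-iodosuccinimide, O=C1CCC(=O)N1I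
Why: Silver-catalysed electrophilic iodination of a terminal alkyne through the silver acetylide is a standard route to 1-iodoalkynes and leaves the tertiary alcohol untouched.

Step 5
Reactants: 6 4-iodo-2-methylbut-3-yn-2-ol
Product: 7 (3Z)-4-iodo-2-methylbut-3-en-2-ol
Conditions: 2-nitrobenzenesulfonohydrazide, Et3N, THF/i-PrOH, rt
Reagents that add atoms: none
Why: Diimide reduction delivers both hydrogens to the same face of the iodoalkyne without cleaving the C–I bond, so the alkene should form with iodine and the carbinol carbon cis (Z).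

Step 6
Reactants: 4 [4-(but-3-yn-1-yl)phenoxy]tri(propan-2-yl)silane; 7 (3Z)-4-iodo-2-methylbut-3-en-2-ol
Product: 8 (3Z)-2-methyl-8-[4-(triisopropylsilyloxy)phenyl]oct-3-en-5-yn-2-ol
Conditions: Pd(PPh3)2Cl2 (3 mol %), CuI (6 mol %), Et3N, THF, rt, degassed
Reagents that add atoms: none
Why: Sonogashira coupling of a vinyl iodide with a terminal alkyne runs at room temperature with retention of the Z geometry and tolerates a free tertiary alcohol.

Step 7
Reactants: 8 (3Z)-2-methyl-8-[4-(triisopropylsilyloxy)phenyl]oct-3-en-5-yn-2-ol; 9 but-3-yn-2-one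
Product: 10 (3E)-4-({(3Z)-2-methyl-8-[4-(triisopropylsilyloxy)phenyl]oct-3-en-5-yn-2-yl}oxy)but-3-en-2-one
Conditions: PMe3 (20 mol %), CH2Cl2, 0 °C to rt, slow addition of 9 (1.5 equiv)
Reagents that add atoms: none
Why: Phosphine-catalysed oxa-Michael addition of an alcohol to an ynone gives the E β-alkoxy enone, is known to work for hindered alcohols with this small phosphine, and stays neutral so the tertiary allylic C–O bond should not ionise.

Step 8
Reactants: 10 (3E)-4-({(3Z)-2-methyl-8-[4-(triisopropylsilyloxy)phenyl]oct-3-en-5-yn-2-yl}oxy)but-3-en-2-one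
Product: 12 triethyl{[(3E)-4-({(3Z)-2-methyl-8-[4-(triisopropylsilyloxy)phenyl]oct-3-en-5-yn-2-yl}oxy)buta-1,3-dien-2-yl]oxy}silane, via potassium dienolate 11 (not isolated)
Conditions: KN(SiMe3)2, THF, −78 °C; then Et3SiCl, −78 to −20 °C; pentane, filtration, no aqueous acid
Reagents that add atoms: chlorotriethylsilane, CC[Si](Cl)(CC)CC (KN(SiMe3)2, C[Si](C)(C)[N-][Si](C)(C)C.[K+], puts potassium into intermediate 11 only)
Why: Kinetic deprotonation of the methyl ketone and O-silylation of the cross-conjugated enolate (silyl enol ether formation) should give the 2-silyloxydiene without exposing the tertiary allylic ether to a Lewis acid.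

Step 9
Reactants: 12 triethyl{[(3E)-4-({(3Z)-2-methyl-8-[4-(triisopropylsilyloxy)phenyl]oct-3-en-5-yn-2-yl}oxy)buta-1,3-dien-2-yl]oxy}silane
Product: 13 triethyl({2,2-dimethyl-5-[2-(4-triisopropylsilyloxyphenyl)ethyl]-6,8a-dihydro-2H-chromen-7-yl}oxy)silane (racemic at C8a)
Conditions: Ni(cod)2 (10 mol %), P(O-2-biphenylyl)3 (30 mol %), THF, rt, argon; filtration through basic alumina, used at once
Reagents that add atoms: none
Why: Proposed new method: zerovalent nickel carrying the bulky, π-acidic phosphite should bind the C4a≡C5 alkyne and the siloxydiene, join C8a to C4a by oxidative cyclisation (closing ring B in a 6-exo-dig sense over the O1–C2–C3=C4 link) to give a seven-membered σ-vinyl/η3-allyl nickelacycle, and then form C5–C6 by reductive elimination, which closes carbocyclic ring A as a 1,4-cyclohexadiene with C4a=C5 and the C7=C8 silyl enol ether. The closest known reaction types are the nickel-catalysed intramolecular [4+2] cycloaddition of unactivated dienynes at room temperature and the thermal intramolecular Diels–Alder reaction of 1-alkoxy-3-silyloxybutadienes; new here are the ring oxygen directly on the diene terminus, the quaternary C2 and a conjugated enyne as the two-carbon partner. Because the metal pathway is stepwise, it should not depend on the poor frontier-orbital match between an electron-rich diene and an unactivated alkyne. The tether can only deliver C8a to C4a, so the arylethyl carbon becomes C5 and the silyloxy carbon C7, while the Z C3=C4 alkene and the gem-dimethyl group at C2 hold the two π systems within bonding distance. The one new stereocentre, C8a, forms as a racemate and needs no control because step 10 removes it. The step must outrun [3,3] rearrangement of the C8=C8a–O1–C2–C3=C4 allyl vinyl ether and ionisation of the tertiary allylic C2–O1 bond, which is why it is run at room temperature under neutral conditions with an electron-poor phosphite that disfavours insertion into C–O bonds.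

Step 10
Reactants: 13 triethyl({2,2-dimethyl-5-[2-(4-triisopropylsilyloxyphenyl)ethyl]-6,8a-dihydro-2H-chromen-7-yl}oxy)silane
Product: 14 triethyl({2,2-dimethyl-5-[2-(4-triisopropylsilyloxyphenyl)ethyl]-2H-chromen-7-yl}oxy)silane
Conditions: DDQ (1.05 equiv), PhMe, 0 °C; filtration
Reagents that add atoms: none
Why: Quinone dehydrogenation of a 1,4-cyclohexadiene (hydride abstraction from the doubly allylic, oxygen-bearing C8a–H, then proton loss from C6) should aromatise ring A, and in toluene the hydroquinone precipitates, so the medium stays non-acidic and the C8a–O1 bond is kept.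

Step 11
Reactants: 14 triethyl({2,2-dimethyl-5-[2-(4-triisopropylsilyloxyphenyl)ethyl]-2H-chromen-7-yl}oxy)silane
Product: 15 2,2-dimethyl-5-[2-(4-triisopropylsilyloxyphenyl)ethyl]-2H-chromen-7-ol
Conditions: K2CO3 (0.2 equiv), MeOH/THF, 0 °C
Reagents that add atoms: none
Why: Base-catalysed methanolysis cleaves an aryl triethylsilyl ether far faster than the hindered aryl triisopropylsilyl ether (selective silyl ether solvolysis), so only the C7 oxygen should be freed.

Step 12
Reactants: 15 2,2-dimethyl-5-[2-(4-triisopropylsilyloxyphenyl)ethyl]-2H-chromen-7-ol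
Product: 16 {4-[2-(2,2-dimethyl-7-[(3-methylbut-2-en-1-yl)oxy]-2H-chromen-5-yl)ethyl]phenoxy}tri(propan-2-yl)silane
Conditions: prenyl bromide, K2CO3, acetone, rt to 40 °C
Reagents that add atoms: 1-bromo-3-methylbut-2-ene, CC(C)=CCBr
Why: Williamson ether synthesis on the phenoxide with a primary allylic bromide in acetone favours O- over C-alkylation and should not disturb the remaining silyl ether.

Step 13
Reactants: 16 {4-[2-(2,2-dimethyl-7-[(3-methylbut-2-en-1-yl)oxy]-2H-chromen-5-yl)ethyl]phenoxy}tri(propan-2-yl)silane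
Product: 17 4-(2-{2,2-dimethyl-7-[(3-methylbut-2-en-1-yl)oxy]-2H-chromen-5-yl}ethyl)phenol (CNP0337021.0)
Conditions: Bu4NF, AcOH, THF, 0 °C to rt
Reagents that add atoms: none
Why: Fluoride desilylation breaks the Si–O bond of the aryl silyl ether, and acetic acid buffers the phenoxide so that the prenyl ether and the chromene should be left alone.

**Compound list**

1 | methyl 3-(4-hydroxyphenyl)propanoate | COC(=O)CCc1ccc(O)cc1 | starting material
2 | methyl 3-[4-(triisopropylsilyloxy)phenyl]propanoate | COC(=O)CCc1ccc(O[Si](C(C)C)(C(C)C)C(C)C)cc1 | intermediate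
3 | 3-[4-(triisopropylsilyloxy)phenyl]propanal | O=CCCc1ccc(O[Si](C(C)C)(C(C)C)C(C)C)cc1 | intermediate
4 | [4-(but-3-yn-1-yl)phenoxy]tri(propan-2-yl)silane | C#CCCc1ccc(O[Si](C(C)C)(C(C)C)C(C)C)cc1 | intermediate
5 | 2-methylbut-3-yn-2-ol | CC(C)(O)C#C | starting material
6 | 4-iodo-2-methylbut-3-yn-2-ol | CC(C)(O)C#CI | intermediate
7 | (3Z)-4-iodo-2-methylbut-3-en-2-ol | CC(C)(O)/C=C\I | intermediate
8 | (3Z)-2-methyl-8-[4-(triisopropylsilyloxy)phenyl]oct-3-en-5-yn-2-ol | CC(C)(O)/C=C\C#CCCc1ccc(O[Si](C(C)C)(C(C)C)C(C)C)cc1 | intermediate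
9 | but-3-yn-2-one | CC(=O)C#C | starting material
10 | (3E)-4-({(3Z)-2-methyl-8-[4-(triisopropylsilyloxy)phenyl]oct-3-en-5-yn-2-yl}oxy)but-3-en-2-one | CC(=O)/C=C/OC(C)(C)/C=C\C#CCCc1ccc(O[Si](C(C)C)(C(C)C)C(C)C)cc1 | intermediate
11 | potassium (3E)-4-({(3Z)-2-methyl-8-[4-(triisopropylsilyloxy)phenyl]oct-3-en-5-yn-2-yl}oxy)buta-1,3-dien-2-olate | [K+].C=C([O-])/C=C/OC(C)(C)/C=C\C#CCCc1ccc(O[Si](C(C)C)(C(C)C)C(C)C)cc1 | intermediate
12 | triethyl{[(3E)-4-({(3Z)-2-methyl-8-[4-(triisopropylsilyloxy)phenyl]oct-3-en-5-yn-2-yl}oxy)buta-1,3-dien-2-yl]oxy}silane | C=C(O[Si](CC)(CC)CC)/C=C/OC(C)(C)/C=C\C#CCCc1ccc(O[Si](C(C)C)(C(C)C)C(C)C)cc1 | intermediate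
13 | triethyl({2,2-dimethyl-5-[2-(4-triisopropylsilyloxyphenyl)ethyl]-6,8a-dihydro-2H-chromen-7-yl}oxy)silane, racemic at C8a | CC1(C)C=CC2=C(CCc3ccc(O[Si](C(C)C)(C(C)C)C(C)C)cc3)CC(O[Si](CC)(CC)CC)=CC2O1 | intermediate
14 | triethyl({2,2-dimethyl-5-[2-(4-triisopropylsilyloxyphenyl)ethyl]-2H-chromen-7-yl}oxy)silane | CC1(C)C=Cc2c(CCc3ccc(O[Si](C(C)C)(C(C)C)C(C)C)cc3)cc(O[Si](CC)(CC)CC)cc2O1 | intermediate
15 | 2,2-dimethyl-5-[2-(4-triisopropylsilyloxyphenyl)ethyl]-2H-chromen-7-ol | CC1(C)C=Cc2c(CCc3ccc(O[Si](C(C)C)(C(C)C)C(C)C)cc3)cc(O)cc2O1 | intermediate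
16 | {4-[2-(2,2-dimethyl-7-[(3-methylbut-2-en-1-yl)oxy]-2H-chromen-5-yl)ethyl]phenoxy}tri(propan-2-yl)silane | CC(C)=CCOc1cc(CCc2ccc(O[Si](C(C)C)(C(C)C)C(C)C)cc2)c2c(c1)OC(C)(C)C=C2 | intermediate
17 | 4-(2-{2,2-dimethyl-7-[(3-methylbut-2-en-1-yl)oxy]-2H-chromen-5-yl}ethyl)phenol | CC(C)=CCOc1cc(CCc2ccc(O)cc2)c2c(c1)OC(C)(C)C=C2 | target

**Step count and risks**

Total steps: 13 (steps 4 and 5 are a side branch). Longest linear sequence: 11 steps (1–3, then 6–13).

Steps most likely to fail:

Step 9, which carries the label for a new method. The nickel centre may insert into the tertiary allylic C2–O1 bond or be held unproductively by the conjugated enyne, so that the cycloaddition stalls or the tether is cleaved; heating to compensate would invite [3,3] rearrangement of the allyl vinyl ether. The fallback uses known chemistry, sets out from alkyne 4 and comes back at phenol 15, keeping a [4+2] construction of ring A in which the alkyne carbons again become C4a and C5, but between separate partners. Lithiation of 4 (n-BuLi, THF, −78 °C) and acylation with N-methoxy-N-methylacetamide should give 6-[4-(triisopropylsilyloxy)phenyl]hex-3-yn-2-one F1. A thermal Diels–Alder reaction of this ynone with 1-methoxy-1,3-bis(trimethylsilyloxy)buta-1,3-diene (PhMe, 80–110 °C), in which the nucleophilic CH2 terminus of the diene bonds to the alkyl-bearing alkyne carbon, should give 1-[6-methoxy-2-(2-{4-(triisopropylsilyloxy)phenyl}ethyl)-4,6-bis(trimethylsilyloxy)cyclohexa-1,4-dien-1-yl]ethan-1-one F2. This adduct is not isolated; on dilute HCl in THF it loses methanol and its trimethylsilyl groups and aromatises to 1-[2,4-dihydroxy-6-(2-{4-(triisopropylsilyloxy)phenyl}ethyl)phenyl]ethan-1-one F3, whose acetyl group already sits between a hydroxyl and the arylethyl chain. Kabbe condensation with acetone (pyrrolidine, EtOH, reflux) then closes ring B as 7-hydroxy-2,2-dimethyl-5-(2-{4-(triisopropylsilyloxy)phenyl}ethyl)-2,3-dihydro-4H-chromen-4-one F4. Reduction (LiAlH4, THF, 0 °C) should give racemic 2,2-dimethyl-5-(2-{4-(triisopropylsilyloxy)phenyl}ethyl)-3,4-dihydro-2H-chromene-4,7-diol F5, and acid-catalysed dehydration (TsOH cat., PhMe, 60 °C) leads to 15, which continues with step 12.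

Step 10. Traces of acid may ionise the doubly allylic C8a–O1 bond, so that ring B opens and the ring oxygen is lost in a 1,4-elimination, or the quinone may attack the silyl enol ether instead of abstracting hydride. The fallback sets out from 13 and comes back at 15, so step 11 is no longer needed. Saegusa–Ito oxidation with Pd(OAc)2 (1.1 equiv, MeCN, rt) converts the silyl enol ether into a divalent palladium enolate. β-Hydride elimination of the C8a hydrogen should give the cross-conjugated dienone 2,2-dimethyl-5-(2-{4-(triisopropylsilyloxy)phenyl}ethyl)-2H-chromen-7(6H)-one F6, which tautomerises at once to phenol 15. No hydride abstraction and no acidic hydroquinone are involved.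

Step 7. The hindered tertiary alcohol may add too slowly, so that butynone oligomerises under the phosphine, or the alkoxide may cyclise onto the alkyne. The fallback sets out from 8 and comes back at 10, using the acceptor best established for tertiary alcohols and forming the methyl ketone C–C bond afterwards. PMe3-catalysed addition of 8 to methyl propiolate (CH2Cl2, 0 °C to rt) should give methyl (2E)-3-({(3Z)-2-methyl-8-[4-(triisopropylsilyloxy)phenyl]oct-3-en-5-yn-2-yl}oxy)prop-2-enoate F7. Aminolysis with MeNH(OMe)·HCl and i-PrMgCl (THF, −20 °C) gives (2E)-N-methoxy-N-methyl-3-({(3Z)-2-methyl-8-[4-(triisopropylsilyloxy)phenyl]oct-3-en-5-yn-2-yl}oxy)prop-2-enamide F8, and MeMgBr (THF, 0 °C) converts this amide into enone 10.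

Further compounds
F1 | step 9 | 6-[4-(triisopropylsilyloxy)phenyl]hex-3-yn-2-one | CC(=O)C#CCCc1ccc(O[Si](C(C)C)(C(C)C)C(C)C)cc1
F2 | step 9 | 1-[6-methoxy-2-(2-{4-(triisopropylsilyloxy)phenyl}ethyl)-4,6-bis(trimethylsilyloxy)cyclohexa-1,4-dien-1-yl]ethan-1-one | CC(=O)C1=C(CCc2ccc(O[Si](C(C)C)(C(C)C)C(C)C)cc2)CC(O[Si](C)(C)C)=CC1(OC)O[Si](C)(C)C
F3 | step 9 | 1-[2,4-dihydroxy-6-(2-{4-(triisopropylsilyloxy)phenyl}ethyl)phenyl]ethan-1-one | CC(=O)c1c(O)cc(O)cc1CCc1ccc(O[Si](C(C)C)(C(C)C)C(C)C)cc1
F4 | step 9 | 7-hydroxy-2,2-dimethyl-5-(2-{4-(triisopropylsilyloxy)phenyl}ethyl)-2,3-dihydro-4H-chromen-4-one | CC1(C)CC(=O)c2c(CCc3ccc(O[Si](C(C)C)(C(C)C)C(C)C)cc3)cc(O)cc2O1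
F5 | step 9 | 2,2-dimethyl-5-(2-{4-(triisopropylsilyloxy)phenyl}ethyl)-3,4-dihydro-2H-chromene-4,7-diol (racemic) | CC1(C)CC(O)c2c(CCc3ccc(O[Si](C(C)C)(C(C)C)C(C)C)cc3)cc(O)cc2O1
F6 | step 10 | 2,2-dimethyl-5-(2-{4-(triisopropylsilyloxy)phenyl}ethyl)-2H-chromen-7(6H)-one | CC1(C)C=CC2=C(CCc3ccc(O[Si](C(C)C)(C(C)C)C(C)C)cc3)CC(=O)C=C2O1
F7 | step 7 | methyl (2E)-3-({(3Z)-2-methyl-8-[4-(triisopropylsilyloxy)phenyl]oct-3-en-5-yn-2-yl}oxy)prop-2-enoate | COC(=O)/C=C/OC(C)(C)/C=C\C#CCCc1ccc(O[Si](C(C)C)(C(C)C)C(C)C)cc1
F8 | step 7 | (2E)-N-methoxy-N-methyl-3-({(3Z)-2-methyl-8-[4-(triisopropylsilyloxy)phenyl]oct-3-en-5-yn-2-yl}oxy)prop-2-enamide | CON(C)C(=O)/C=C/OC(C)(C)/C=C\C#CCCc1ccc(O[Si](C(C)C)(C(C)C)C(C)C)cc1
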